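| flask | E | G | J | remark | time |
|---|---|---|---|---|---|
| south-east | 1 M | 1.1 M | 10 mM | the very flask that is asked about, followed so far |  |
| north-west | 1 M | 1.1 M | 20 mM | run made earlier |  |
| flask | 1.0 M | 1.10 M | 10.0 mM |  | 10 h |

| run | time / h | D / % | E / % |
|---|---|---|---|
| south-east | 0.250 | 37.8 | 61.4 |
| south-east | 0.833 | 55.2 | 44.2 |
| south-east | 1.33 | 57.0 | 40.9 |
| south-east | 2.00 | 58.0 | 40.7 |
| south-east | 3.00 | 58.4 | 40.5 |
| south-east | 4.00 | 58.7 | 40.5 |
| south-east | 5.00 | 58.5 | 39.3 |
| north-west | 0.500 | 49.7 | 48.9 |
| north-west | 0.833 | 54.7 | 43.0 |
| north-west | 1.33 | 57.9 | 40.4 |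
| north-west | 2.00 | 57.2 | 39.6 |
| north-west | 3.00 | 58.4 | 40.4 |
| north-west | 5.00 | 57.8 | 39.0 |
| north-west | 8.00 | 57.2 | 39.5 |

(scatter of a reading: 0.5 percentage points)

- each monomer carries two end groups and J one, which caps an end: a chain counts once for every two ends that are left, dead ends included; the units are half of the end groups of the two monomers charged
- the numbers in the tables scatter with a standard deviation of 0.5 percentage points
- a link that another step uses up counts as cut, two dead ends; so do two ends of one kind that react with each other

1. average number of monomer units in a chain (unreacted monomers counted as chains of one) at 10 h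
2. part of the E that has reacted at 10 h

- A leftover opens the ladder: D and E leave 0.800 % of the E unaccounted at 0.250 h in the south-east run, and 1.40 % at 0.500 h in the north-west run, which has twice the J. Within the scatter of 0.5 percentage points, that fits one E capped per J, so this reckoning puts capping on the first rung, and c(E) = 0.990 M remains for linking.
- Linking is the next rung: in the south-east run D reaches 57.0 % by 1.33 h, and E then barely moves. From 2.00 h on, E averages 0.403 M.
- The stop leaves a gap in the south-east run: linking has used 0.587 M of E and, one for one, as much G, so 0.513 M of the G charged is unaccounted for.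
- This reckoning treats that gap as G lost by itself, first order, racing the link. Integrating the race gives lost G = c×·ln(c(E) at start / c(E) at stop), so the south-east readings give c× = 0.569 M: the c(E) at which G vanishes by itself as fast as it links, a selectivity factor in concentration form.
- Any later rung stays within the scatter of these readings: D in the north-west run reads 57.2 % at 2.00 h and 57.2 % at 8.00 h. Holding the plateau to 10 h gives c = 59.7 % and dp = 2.25.
- The forecast gives dp 2.23 (2.17 to 2.28) and c 60.2 % (59.2 % to 61.8 %), holding the same plateau but reading it differently: “the linking step looks reversible”.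

    E + J → L (k = 0.860 /M/min)
    E + G → D (k = 0.0460 /M/min)
    G → Z (k = 0.0260 /min)
    D → X (k = 4.20 × 10⁻⁵ /min)

- The flask gives dp 2.21 and c 59.9 %, inside the forecast's ranges. At 10 h the flask holds G at 0 % of its charge, less than E at 40 % of its own, and the plateau carried forward stood. Put back in with that E, c× gives 0.515 M of G lost, beside Z at 0.511 M.
- In a neighbour flask charged with 0.40 M of E, all else as in the recipe, c(E) starts at 0.390 M after capping, and the stop obeys c(E) = start·exp(−(G charged − start + c(E))/c×). A first round with c(E) at nothing gives 0.112 M; put back, it gives 0.0921 M, so c = 77.0 %. The computed neighbour flask gives 76.6 %.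

(The readings were generated by integration for an exercise; noise was put on by code.)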